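**Retrosynthetic overview**

1. Target 20 comes from the 6α-acrylate 19 by a last-step Morita–Baylis–Hillman hydroxymethylation; before that, two Luche reductions set 1β-OH and 3β-OH, and two methylenations give C11=C13 and C4=C15.
2. All of this is done on the trans-fused enedione 8, which is the C5 epimer of the cis Diels–Alder adduct 7.
3. Key disconnection: C9–C10 and C5–C6 are cut together, giving diene 5 (C6–C9 with the C11–C12 arm) and 2-methoxy-5-methyl-1,4-benzoquinone 6.
4. Enabling feature: in ring A, C1 (O) and C4 (=CH2, a former C=O) sit para across the C5–C10 bond and C3 carries O, so ring A is a reduced methoxytoluquinone whose C5=C10 bond is a dienophile; in ring B the oxygen on C6, next to C5, is the terminus of a 1-oxy diene.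
5. Ring order: ring A is bought intact as 6; ring B is closed in the key step; no other ring is formed.

Key step: step 4

Numbering: eudesmane numbering is used (C10 = quaternary carbon with methyl C14; C5 = ring-fusion CH; ring A = C1–C5 and C10; ring B = C5–C10; C15 = methylene carbon on C4; C11–C13 = acrylate arm on C7); β means the face of C14, and 5-H and 7-H are α unless stated.

Assumption: 1 and 6 are taken as purchasable; 6 is otherwise one oxidation step from 2-methoxy-5-methylphenol.

**Step 1**
Reactants: 1 methyl (E)-4,4-dimethoxybut-2-enoate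
Product: 2 methyl 3-(dimethoxymethyl)pent-4-enoate (racemic)
Conditions: CH2=CHMgBr (1.3 equiv), CuBr·SMe2 (10 mol %), THF, −78 → −30 °C; then H2O
Reagents that add atoms: vinylmagnesium bromide C=C[Mg]Br
Why: Copper-catalysed conjugate addition of a vinyl Grignard reagent to the enoate puts the vinyl group β to the ester, and the new stereocentre does not matter because it becomes trigonal in step 2.

**Step 2**
Reactants: 2 methyl 3-(dimethoxymethyl)pent-4-enoate
Product: 4 methyl (E)-3-formylpent-3-enoate, via methyl 3-formylpent-4-enoate 3 (not isolated)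
Conditions: 1 M HCl, THF, rt; then Et3N (0.1 equiv), CH2Cl2, rt
Reagents that add atoms: water O
Why: Acetal hydrolysis followed by base-mediated migration of the β,γ double bond into conjugation with the aldehyde should give the thermodynamic E enal (formyl trans to methyl), since the weak base enolises only the aldehyde.

**Step 3**
Reactants: 4 methyl (E)-3-formylpent-3-enoate
Product: 5 methyl (3E)-3-{[(tert-butyldimethylsilyl)oxy]methylidene}pent-4-enoate
Conditions: TBSOTf (1.1 equiv), Et3N (1.5 equiv), Et2O, 0 °C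
Reagents that add atoms: tert-butyldimethylsilyl trifluoromethanesulfonate CC(C)(C)[Si](C)(C)OS(=O)(=O)C(F)(F)F
Why: Silyl dienol ether formation by O-silylation and γ-deprotonation of the enal, whose preferred s-trans conformation places the silyloxy group trans to the new vinyl group (the E diene that can reach the s-cis form).

**Step 4**
Reactants: 5 methyl (3E)-3-{[(tert-butyldimethylsilyl)oxy]methylidene}pent-4-enoate and 6 2-methoxy-5-methyl-1,4-benzoquinone
Product: 7 methyl 6α-[(tert-butyldimethylsilyl)oxy]-3-methoxy-1,4-dioxo-13,15-dinor-5β-eudesma-2,7-dien-12-oate (cis-fused)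
Conditions: BINOL (20 mol %, used as whichever enantiomer delivers 7), TiCl2(OiPr)2 (20 mol %), 4 Å molecular sieves (removed before use), CH2Cl2, −40 °C
Reagents that add atoms: none
Why: This is an intermolecular quinone Diels–Alder reaction with a 1-oxygenated diene under chiral Lewis acid catalysis, the reaction type of the classical methoxytoluquinone–butadiene cycloaddition and of BINOL–titanium-catalysed quinone cycloadditions; the titanium centre chelates the C4 carbonyl oxygen and the C3 methoxy oxygen of 6, so the C5=C10 bond reacts as a β-methyl enone polarised towards C10. Ring B closes in one suprafacial [4+2] event (a six-membered ring from a four-atom and a two-atom component, no tether), the nucleophilic unsubstituted diene terminus C9 bonding to C10 and the oxygenated terminus C6 bonding to C5. Site selectivity (C5=C10, not C2=C3) comes from the methoxy group, which makes C2=C3 a deactivated vinylogous ester; regioselectivity comes from chelation at C4 together with the donor on C6. The quaternary C10 and C5 arise cis because addition is suprafacial on the ring dienophile; C6 is set by the endo transition state of the E diene, which puts the silyloxy group trans to the C5 hydrogen; the absolute configuration of all three is set by the BINOL ligand shielding one face of the chelated quinone. C5 is formed in the cis sense on purpose and is corrected in step 5; which ligand antipode leads to 7 and not its mirror image is to be fixed on the first run.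

**Step 5**
Reactants: 7 cis-fused adduct
Product: 8 methyl 6α-[(tert-butyldimethylsilyl)oxy]-3-methoxy-1,4-dioxo-13,15-dinor-5α-eudesma-2,7-dien-12-oate (trans-fused)
Conditions: K2CO3 (0.2 equiv), MeOH/THF, 0 °C
Reagents that add atoms: none
Why: Base-mediated epimerisation through the C4 enolate (the only enolisable position) should favour the trans isomer, as in the classical methoxytoluquinone adduct series, because with C1, C4 and C8 trigonal the axial C14 methyl has a single syn-axial hydrogen, and the protic medium keeps the enolate short-lived.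

**Step 6**
Reactants: 8 trans-fused enedione
Product: 9 methyl 6α-[(tert-butyldimethylsilyl)oxy]-3-methoxy-1,4-dioxo-13,15-dinoreudesm-2-en-12-oate (7α-H)
Conditions: H2 (1 atm), [Ir(cod)(PCy3)(py)]PF6 (5 mol %), CH2Cl2, 0 °C → rt
Reagents that add atoms: none
Why: Homogeneous hydrogenation of the trisubstituted C7=C8 bond should leave the push–pull C2=C3 bond alone and add hydrogen from the α-face opposite the axial C14 methyl, so that the C7 arm becomes β (equatorial, trans to the 6α-silyloxy group).

**Step 7**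
Reactants: 9 saturated enedione
Product: 10 methyl 6α-[(tert-butyldimethylsilyl)oxy]-3-methoxy-1-oxo-13-noreudesma-2,4(15)-dien-12-oate
Conditions: Zn, CH2Br2, TiCl4, THF/CH2Cl2, 0 °C → rt
Reagents that add atoms: dibromomethane BrCBr
Why: Takai–Lombardo methylenation is non-basic (no enolisation at C5) and selective for the ketone at C4 over the vinylogous ester carbonyl C1 and the methyl ester.

**Step 8**
Reactants: 10 dienone
Product: 11 methyl 6α-[(tert-butyldimethylsilyl)oxy]-1β-hydroxy-3-methoxy-13-noreudesma-2,4(15)-dien-12-oate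
Conditions: NaBH4, CeCl3·7H2O, MeOH, −20 → 0 °C; NaHCO3 work-up
Reagents that add atoms: none
Why: Luche 1,2-reduction of the C1 carbonyl spares the ester, and hydride attacks the α-face away from the adjacent axial C14 methyl, giving the 1β (equatorial) alcohol.

**Step 9**
Reactants: 11 allylic alcohol
Product: 12 methyl 6α-[(tert-butyldimethylsilyl)oxy]-3-methoxy-1β-[(triisopropylsilyl)oxy]-13-noreudesma-2,4(15)-dien-12-oate
Conditions: TIPSOTf, 2,6-lutidine, CH2Cl2, −78 °C
Reagents that add atoms: triisopropylsilyl trifluoromethanesulfonate CC(C)[Si](C(C)C)(C(C)C)OS(=O)(=O)C(F)(F)F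
Why: Silylation turns the C1 oxygen into a poor leaving group, so that the later acid hydrolysis of the dienol ether does not ionise C1–O (no 1,3-carbonyl transposition), and it keeps C1–O masked during the C6 acylation.

**Step 10**
Reactants: 12 bis-silyl ether
Product: 15 methyl 6α-[(tert-butyldimethylsilyl)oxy]-3-methoxy-1β-[(triisopropylsilyl)oxy]eudesma-2,4(15),11(13)-trien-12-oate, via Mannich base 13 (not isolated), via trimethylammonium iodide 14 (not isolated)
Conditions: LiN(iPr)2, THF, −78 °C; CH2=NMe2+ I− (1.05 equiv), −78 → 0 °C; then MeI, MeOH, rt; then DBU, CH2Cl2, rt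
Reagents that add atoms: N,N-dimethylmethyleneiminium iodide C=[N+](C)C.[I-]
Why: Ester α-methylenation (enolate Mannich reaction with Eschenmoser's salt, quaternisation, elimination) should be clean here because the ester CH2 is the only acidic site and ring A holds no electrophile at this stage.

**Step 11**
Reactants: 15 acrylate
Product: 16 methyl 6α-hydroxy-3-oxo-1β-[(triisopropylsilyl)oxy]eudesma-4(15),11(13)-dien-12-oate
Conditions: HF·pyridine, pyridine, THF/H2O, 0 °C → rt
Reagents that add atoms: water O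
Why: Acid hydrolysis of the 2-methoxy-1,3-diene (protonation at C2, water at C3) unmasks the C3 ketone with C4=C15 intact, while the secondary TBS ether at C6 is cleaved in preference to the more robust TIPS ether at C1.

**Step 12**
Reactants: 16 hydroxy enone
Product: 17 methyl 6α-(acryloyloxy)-3-oxo-1β-[(triisopropylsilyl)oxy]eudesma-4(15),11(13)-dien-12-oate
Conditions: CH2=CHCOCl, iPr2NEt, CH2Cl2, −30 → 0 °C
Reagents that add atoms: acryloyl chloride C=CC(=O)Cl
Why: O-acylation of the only free hydroxyl with a small, reactive acyl chloride, run cold so that the hydroxy ester does not lactonise first.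

**Step 13**
Reactants: 17 keto diacrylate
Product: 18 methyl 6α-(acryloyloxy)-3β-hydroxy-1β-[(triisopropylsilyl)oxy]eudesma-4(15),11(13)-dien-12-oate
Conditions: NaBH4, CeCl3·7H2O, MeOH, −78 °C
Reagents that add atoms: none
Why: Luche 1,2-reduction of the exocyclic enone is fast enough at low temperature to spare both acrylates, and axial hydride delivery from the α-face gives the equatorial 3β alcohol.

**Step 14**
Reactants: 18 silyl ether
Product: 19 methyl 6α-(acryloyloxy)-1β,3β-dihydroxyeudesma-4(15),11(13)-dien-12-oate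
Conditions: HF·pyridine, THF, 0 °C → rt
Reagents that add atoms: none
Why: Fluoride-mediated desilylation under buffered, non-basic conditions that acrylates and the allylic alcohol tolerate.

**Step 15**
Reactants: 19 diol acrylate
Product: 20 methyl 1β,3β-dihydroxy-6α-{[2-(hydroxymethyl)acryloyl]oxy}eudesma-4(15),11(13)-dien-12-oate (target)
Conditions: aq. HCHO (37 %), DABCO (1 equiv), 1,4-dioxane/H2O, rt
Reagents that add atoms: formaldehyde C=O
Why: Morita–Baylis–Hillman reaction of an acrylate ester with formaldehyde, in which only the C6 acrylate has the α-hydrogen required, the α-substituted C11–C13 acrylate and the free hydroxyls are spectators, and no stereocentre is formed.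

**Compound list**

1 | methyl (E)-4,4-dimethoxybut-2-enoate | COC(OC)/C=C/C(=O)OC | starting material
2 | methyl 3-(dimethoxymethyl)pent-4-enoate (racemic) | COC(OC)C(C=C)CC(=O)OC | intermediate
3 | methyl 3-formylpent-4-enoate | O=CC(C=C)CC(=O)OC | intermediate (not isolated)
4 | methyl (E)-3-formylpent-3-enoate | C/C=C(/C=O)CC(=O)OC | intermediate
5 | methyl (3E)-3-{[(tert-butyldimethylsilyl)oxy]methylidene}pent-4-enoate | C=C/C(CC(=O)OC)=C/O[Si](C)(C)C(C)(C)C | intermediate
6 | 2-methoxy-5-methyl-1,4-benzoquinone | COC1=CC(=O)C(C)=CC1=O | starting material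
7 | methyl 6α-[(tert-butyldimethylsilyl)oxy]-3-methoxy-1,4-dioxo-13,15-dinor-5β-eudesma-2,7-dien-12-oate | CC(C)(C)[Si](C)(C)O[C@@H]1[C@@H]2C(=O)C(OC)=CC(=O)[C@]2(C)CC=C1CC(=O)OC | intermediate
8 | methyl 6α-[(tert-butyldimethylsilyl)oxy]-3-methoxy-1,4-dioxo-13,15-dinor-5α-eudesma-2,7-dien-12-oate | CC(C)(C)[Si](C)(C)O[C@@H]1[C@H]2C(=O)C(OC)=CC(=O)[C@]2(C)CC=C1CC(=O)OC | intermediate
9 | methyl 6α-[(tert-butyldimethylsilyl)oxy]-3-methoxy-1,4-dioxo-13,15-dinoreudesm-2-en-12-oate | CC(C)(C)[Si](C)(C)O[C@@H]1[C@H]2C(=O)C(OC)=CC(=O)[C@]2(C)CC[C@H]1CC(=O)OC | intermediate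
10 | methyl 6α-[(tert-butyldimethylsilyl)oxy]-3-methoxy-1-oxo-13-noreudesma-2,4(15)-dien-12-oate | CC(C)(C)[Si](C)(C)O[C@@H]1[C@H]2C(=C)C(OC)=CC(=O)[C@]2(C)CC[C@H]1CC(=O)OC | intermediate
11 | methyl 6α-[(tert-butyldimethylsilyl)oxy]-1β-hydroxy-3-methoxy-13-noreudesma-2,4(15)-dien-12-oate | CC(C)(C)[Si](C)(C)O[C@@H]1[C@H]2C(=C)C(OC)=C[C@@H](O)[C@]2(C)CC[C@H]1CC(=O)OC | intermediate
12 | methyl 6α-[(tert-butyldimethylsilyl)oxy]-3-methoxy-1β-[(triisopropylsilyl)oxy]-13-noreudesma-2,4(15)-dien-12-oate | CC(C)(C)[Si](C)(C)O[C@@H]1[C@H]2C(=C)C(OC)=C[C@@H](O[Si](C(C)C)(C(C)C)C(C)C)[C@]2(C)CC[C@H]1CC(=O)OC | intermediate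
13 | methyl 13-(dimethylamino)-6α-[(tert-butyldimethylsilyl)oxy]-3-methoxy-1β-[(triisopropylsilyl)oxy]eudesma-2,4(15)-dien-12-oate (C11 epimers) | CC(C)(C)[Si](C)(C)O[C@@H]1[C@H]2C(=C)C(OC)=C[C@@H](O[Si](C(C)C)(C(C)C)C(C)C)[C@]2(C)CC[C@H]1C(CN(C)C)C(=O)OC | intermediate (not isolated)
14 | 13-(trimethylammonio) analogue of 13, iodide | CC(C)(C)[Si](C)(C)O[C@@H]1[C@H]2C(=C)C(OC)=C[C@@H](O[Si](C(C)C)(C(C)C)C(C)C)[C@]2(C)CC[C@H]1C(C[N+](C)(C)C)C(=O)OC.[I-] | intermediate (not isolated)
15 | methyl 6α-[(tert-butyldimethylsilyl)oxy]-3-methoxy-1β-[(triisopropylsilyl)oxy]eudesma-2,4(15),11(13)-trien-12-oate | CC(C)(C)[Si](C)(C)O[C@@H]1[C@H]2C(=C)C(OC)=C[C@@H](O[Si](C(C)C)(C(C)C)C(C)C)[C@]2(C)CC[C@H]1C(=C)C(=O)OC | intermediate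
16 | methyl 6α-hydroxy-3-oxo-1β-[(triisopropylsilyl)oxy]eudesma-4(15),11(13)-dien-12-oate | O[C@@H]1[C@H]2C(=C)C(=O)C[C@@H](O[Si](C(C)C)(C(C)C)C(C)C)[C@]2(C)CC[C@H]1C(=C)C(=O)OC | intermediate
17 | methyl 6α-(acryloyloxy)-3-oxo-1β-[(triisopropylsilyl)oxy]eudesma-4(15),11(13)-dien-12-oate | C=CC(=O)O[C@@H]1[C@H]2C(=C)C(=O)C[C@@H](O[Si](C(C)C)(C(C)C)C(C)C)[C@]2(C)CC[C@H]1C(=C)C(=O)OC | intermediate
18 | methyl 6α-(acryloyloxy)-3β-hydroxy-1β-[(triisopropylsilyl)oxy]eudesma-4(15),11(13)-dien-12-oate | C=CC(=O)O[C@@H]1[C@H]2C(=C)[C@@H](O)C[C@@H](O[Si](C(C)C)(C(C)C)C(C)C)[C@]2(C)CC[C@H]1C(=C)C(=O)OC | intermediate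
19 | methyl 6α-(acryloyloxy)-1β,3β-dihydroxyeudesma-4(15),11(13)-dien-12-oate | C=CC(=O)O[C@@H]1[C@H]2C(=C)[C@@H](O)C[C@@H](O)[C@]2(C)CC[C@H]1C(=C)C(=O)OC | intermediate
20 | methyl 1β,3β-dihydroxy-6α-{[2-(hydroxymethyl)acryloyl]oxy}eudesma-4(15),11(13)-dien-12-oate (CNP0247525.1) | C=C(CO)C(=O)O[C@@H]1[C@H]2C(=C)[C@@H](O)C[C@@H](O)[C@]2(C)CC[C@H]1C(=C)C(=O)OC | target

**Step count and risks**

Total step count: 15. Longest linear sequence: 15 steps (1 → 20; 6 enters at step 4).

Steps most likely to fail:

1. Step 5 (C5 epimerisation). The C4 enolate may expel the C6 silyloxy group (β-elimination to a C5=C6 dienone), or the cis/trans equilibrium may not lie far enough on the trans side. The fallback sets out from 7 and comes back at 10; it removes the C5 hydrogen on purpose and returns it by a sigmatropic hydrogen transfer. KN(SiMe3)2 and PhNTf2 (THF, −78 °C) convert 7 into the C4 dienyl triflate F1. Hydrogenation as in step 6 gives the 7α-H triflate F2. Stille coupling with Bu3SnCH2OH (Pd(PPh3)4, dioxane, 80 °C) gives the C15 allylic alcohol F3. Mitsunobu reaction with 2-nitrobenzenesulfonylhydrazide (PPh3, DEAD, THF, −30 °C) gives the sulfonylhydrazine F4, which on warming loses the sulfinic acid to give the allylic diazene F5. Retro-ene loss of N2 from F5 moves the double bond to C4=C15 and should deliver hydrogen to C5 on the face opposite the C14 methyl, giving 10; steps 5 to 7 are then not needed.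

2. Step 4 (Diels–Alder). The trisubstituted C5=C10 bond may react slowly under the chiral catalyst, facial discrimination may be poor, or Mukaiyama–Michael addition may occur without ring closure. The fallback sets out from 5 and 6 and comes back at 8. Chelation-controlled cycloaddition with SnCl4 (1 equiv, CH2Cl2, −78 °C) gives 7 as a racemate with its enantiomer F6. Step 5 then gives 8 together with its enantiomer F7, and preparative chromatography on a chiral stationary phase (amylose tris(3,5-dimethylphenylcarbamate)) provides 8.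

3. Step 15 (Morita–Baylis–Hillman). Addition of the amine to the hindered C6 acrylate may be slow, so that ester hydrolysis or oligomer formation with formaldehyde competes. The fallback sets out from 16 and comes back at 20; the hydroxymethyl group is brought in preformed. Purchased methyl 2-(hydroxymethyl)acrylate is silylated (TBSCl, imidazole, DMF) to the silyl ether F8 and saponified (LiOH, THF/H2O) to the acid F9. Yamaguchi esterification of 16 with F9 (2,4,6-trichlorobenzoyl chloride, Et3N, DMAP, toluene) gives the ester F10. Luche reduction as in step 13 gives the 3β-alcohol F11, and HF·pyridine removes both silyl groups to give 20.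

**Further compounds**

F1 | step 5 | methyl 6α-[(tert-butyldimethylsilyl)oxy]-3-methoxy-1-oxo-4-{[(trifluoromethyl)sulfonyl]oxy}-13,15-dinoreudesma-2,4,7-trien-12-oate | CC(C)(C)[Si](C)(C)O[C@@H]1C2=C(OS(=O)(=O)C(F)(F)F)C(OC)=CC(=O)[C@]2(C)CC=C1CC(=O)OC
F2 | step 5 | methyl 6α-[(tert-butyldimethylsilyl)oxy]-3-methoxy-1-oxo-4-{[(trifluoromethyl)sulfonyl]oxy}-13,15-dinoreudesma-2,4-dien-12-oate (7α-H) | CC(C)(C)[Si](C)(C)O[C@@H]1C2=C(OS(=O)(=O)C(F)(F)F)C(OC)=CC(=O)[C@]2(C)CC[C@H]1CC(=O)OC
F3 | step 5 | methyl 6α-[(tert-butyldimethylsilyl)oxy]-15-hydroxy-3-methoxy-1-oxo-13-noreudesma-2,4-dien-12-oate | CC(C)(C)[Si](C)(C)O[C@@H]1C2=C(CO)C(OC)=CC(=O)[C@]2(C)CC[C@H]1CC(=O)OC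
F4 | step 5 | 15-[1-(2-nitrobenzenesulfonyl)hydrazinyl] analogue of F3 | CC(C)(C)[Si](C)(C)O[C@@H]1C2=C(CN(N)S(=O)(=O)c3ccccc3[N+](=O)[O-])C(OC)=CC(=O)[C@]2(C)CC[C@H]1CC(=O)OC
F5 | step 5 | 15-diazenyl analogue of F3 (allylic diazene) | CC(C)(C)[Si](C)(C)O[C@@H]1C2=C(CN=N)C(OC)=CC(=O)[C@]2(C)CC[C@H]1CC(=O)OC
F6 | step 4 | enantiomer of 7 | CC(C)(C)[Si](C)(C)O[C@H]1[C@H]2C(=O)C(OC)=CC(=O)[C@@]2(C)CC=C1CC(=O)OC
F7 | step 4 | enantiomer of 8 | CC(C)(C)[Si](C)(C)O[C@H]1[C@@H]2C(=O)C(OC)=CC(=O)[C@@]2(C)CC=C1CC(=O)OC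
F8 | step 15 | methyl 2-{[(tert-butyldimethylsilyl)oxy]methyl}prop-2-enoate | C=C(CO[Si](C)(C)C(C)(C)C)C(=O)OC
F9 | step 15 | 2-{[(tert-butyldimethylsilyl)oxy]methyl}prop-2-enoic acid | C=C(CO[Si](C)(C)C(C)(C)C)C(=O)O
F10 | step 15 | methyl 6α-[(2-{[(tert-butyldimethylsilyl)oxy]methyl}acryloyl)oxy]-3-oxo-1β-[(triisopropylsilyl)oxy]eudesma-4(15),11(13)-dien-12-oate | C=C(CO[Si](C)(C)C(C)(C)C)C(=O)O[C@@H]1[C@H]2C(=C)C(=O)C[C@@H](O[Si](C(C)C)(C(C)C)C(C)C)[C@]2(C)CC[C@H]1C(=C)C(=O)OC
F11 | step 15 | methyl 6α-[(2-{[(tert-butyldimethylsilyl)oxy]methyl}acryloyl)oxy]-3β-hydroxy-1β-[(triisopropylsilyl)oxy]eudesma-4(15),11(13)-dien-12-oate | C=C(CO[Si](C)(C)C(C)(C)C)C(=O)O[C@@H]1[C@H]2C(=C)[C@@H](O)C[C@@H](O[Si](C(C)C)(C(C)C)C(C)C)[C@]2(C)CC[C@H]1C(=C)C(=O)OC
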